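## Analysis of the target

The target 23 is a 3,3a,4,5-tetrahydro-1-benzofuran-6(2H)-one. Ring A (O1, C2, C3, C3a, C7a) is a dihydrofuran, and ring B (C3a, C4, C5, C6, C7, C7a) is a cyclohexenone in which O1–C7a=C7(OMe)–C6=O forms a doubly oxygenated vinylogous ester. It has four stereocentres: C2 (R, methyl), C3 (S, 3,4,5-trimethoxyphenyl), C3a (R, quaternary, allyl) and C5 (S, methoxy). The C2 methyl and the C3 aryl group are trans; the C3a allyl group is trans to the aryl group and so lies on the face of the methyl group; the C5 methoxy group lies on that same face, 1,3-cis to the allyl group across C4. The sensitive groups are the terminal alkene (no hydrogenation once it is present), the enolisable α-methoxy ketone at C5, and, one stage earlier, a 3a-allyl cyclohexadienone that can lose its allyl group by [3,3] shifts towards aromatic isomers. The difficulty is the contiguous C2–C3–C3a triad ending in a quaternary carbon, a fourth centre remote from it, and a ring B that carries the oxygen pattern of a 1,2,3-trioxygenated benzene at a non-aromatic oxidation level. The strategy rests on reading ring A of an aromatic precursor as a trans-2-methyl-3-aryl-2,3-dihydrobenzofuran: O1–C7a–C3a–C3 is then an ortho-quinone methide, and C2 with its methyl group is a one-carbon ylide partner.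

## Retrosynthetic reasoning

**C5–H and C4–H (23 ⇒ 21).** The epimerisable C5 centre is set last. Removing the hydrogens at C4 and C5 gives the cross-conjugated dienone 21, whose C4=C5 arm is the only one with a β-hydrogen. The forward reaction must deliver hydride to C4 and then protonate the enolate 22 at C5 under kinetic control, on the face away from the allyl group.

**C3a–allyl (21 ⇒ 18 + 19).** A 4,4-disubstituted cyclohexadienone is the retron of an oxidatively dearomatised para-alkyl phenol. Cutting the C3a–allyl bond returns ring B to the phenol 18 and the allyl group to the silane 19. This keeps ring B aromatic, and therefore robust, through all earlier steps, and places the new quaternary centre next to C3, whose aryl group can direct the incoming allyl group to the opposite face.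

**C6–O protection (18 ⇒ 17).** The C6 oxygen must be masked while the quinone methide is generated, otherwise the para-quinone methide would form. Benzyl survives strong base and is removed by hydrogenolysis before the alkene is introduced.

**C2–C3 and O1–C2 (17 ⇒ 15 + 13, from 8 and 12).** This is the (4+1) disconnection. Both stereocentres of ring A and the ring itself arise in one step from the ortho-quinone methide 15 and the ethylide 13. The chirality is carried by a recoverable C2-symmetric sulfide, and the benzylic centre of the benzhydrol 8 can be racemic because it becomes sp2. Hydroxide cannot leave from the dianion of 8, so the carbinol is acylated in the flask to the carbonate 14, which eliminates to 15 at low temperature. On the steric model of the ylide, the required 2R configuration calls for the (2S,5S) sulfonium salt 12.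

**C3–C3a (8 ⇒ 5 + 6).** The diaryl carbinol is cut at the aryl–carbon bond. The phenol 5 has a single free ortho position, so a magnesium-templated addition to the aldehyde 6 can only take place there.

**Oxygen pattern (5 ⇒ 3 ⇒ 2 ⇒ 1).** The phenol oxygen is introduced by formylation of 2 and oxidative replacement of the formyl group. The central oxygen of 1 is the one that is benzylated, which fixes the later C6 oxygen.

**Sulfonium salt (12 ⇒ 11 ⇒ 10 ⇒ 9).** The thiolane 11 comes from the diol 9 by double inversion through 10. S-Ethylation of a C2-symmetric sulfide gives a single sulfonium salt.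

## Alternatives that were turned down

Alternative 1: Ring B is cut at C3a–C4 and C7–C7a, and the aryl group is added last. The allylated tetronic acid A2 would add through its C3 (the later C3a) to the vinyl ketone A3. The methoxymethyl ketone enolate would then acylate the lactone carbonyl, and re-closure of ring A on C7a would give the bicyclic diketone A1. In its favour, C2 comes from the chiral pool, the quaternary C3a is made by alkylating a stabilised enolate, and no dearomatisation is needed. On the formation of C3a it is stronger than the chosen route, which has a regiochemical question there. Against it, C3a and C5 are set only relative to a remote methyl group, and A3 is a labile, doubly activated vinyl ketone. The aryl group must then be added to a neopentyl C3 ketone in the presence of the C6 carbonyl. The resulting tertiary benzylic alcohol must be deoxygenated with control of the C3 configuration, through a cation placed next to C3a and its pendant alkene, where cyclisation and 1,2-shifts are likely. The chosen route offers instead the C2/C3 pair in one reagent-controlled step, with the aryl group present from the start.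

Alternative 2: Both rings are cut at once, at C3a–C7a and C4–C5. An intramolecular Diels–Alder reaction of the triene A5 would join a tetra-oxygenated diene to a 1,1-disubstituted alkene and give the silyl enol ether A4. In its favour, two rings and the quaternary centre form in one step, the allyl group is present from the start without any regiochemical question, and C2/C3 can be set by acyclic methods. Against it, an electron-rich diene and an unactivated alkene held by a three-atom tether have no electronic match, so forcing conditions would be needed that such a diene is unlikely to tolerate. Two tetrasubstituted enol ether geometries must be made and kept. A4 also emerges with sp3 C7a–H and the wrong C5 configuration, so that desilylation, dehydrogenation to C7=C7a and epimerisation would follow. The chosen route is shorter and uses the benzene ring as a stable carrier of the oxygen pattern.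

Alternative 3: Ring A is cut at O1–C7a. The prochiral dienone alcohol A7 would close by 5-exo oxa-Michael addition of its C2 alkoxide to one of the two enone arms, and the enolate would be silylated to give A6. In its favour, C3a is not stereogenic when the allyl group is introduced, which removes the facial question of the chosen route, and the cis ring fusion is automatic. Against it, the oxygen adds to a β-CH, so C7a ends up sp3 and must be dehydrogenated back to the vinylogous ester before the same final reduction as in the chosen route. The β-alkoxy ketone can revert by retro-Michael reaction, and the choice between the two enone arms, which fixes C3a, rests on a modest conformational bias. A7 also still needs a dearomative para-allylation, with the same regiochemical question, and a separate acyclic synthesis of the C2/C3 pair. The chosen route needs no redox correction and sets C2 and C3 together.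

Key step: step 8

## Route

Assumption: the sense of induction of the thiolanium ylide is taken from the steric model given in step 8, which calls for the (2S,5S) salt 12; the quinone methide 15 is drawn as its E isomer.

Step 1
Reactants: 1 2,6-dimethoxyphenol
Product: 2 2-(benzyloxy)-1,3-dimethoxybenzene
Conditions: BnBr, K2CO3, DMF, 60 °C
Reagents that add atoms: benzyl bromide, BrCc1ccccc1
Why: Williamson etherification of the phenoxide.

Step 2
Reactants: 2 2-(benzyloxy)-1,3-dimethoxybenzene
Product: 3 3-(benzyloxy)-2,4-dimethoxybenzaldehyde
Conditions: POCl3, DMF, 80 °C; then aq. NaOAc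
Reagents that add atoms: N,N-dimethylformamide, CN(C)C=O (formyl carbon); water, O (carbonyl oxygen)
Why: Vilsmeier–Haack formylation; C4 of 2 is ortho to one methoxy group and para to the other, whereas C5 is activated only by the twisted central benzyloxy group.

Step 3
Reactants: 3 3-(benzyloxy)-2,4-dimethoxybenzaldehyde
Product: 5 3-(benzyloxy)-2,4-dimethoxyphenol, via aryl formate 4 (not isolated)
Conditions: mCPBA, CH2Cl2, 0 °C to rt; then K2CO3 (cat.), MeOH, rt
Reagents that add atoms: 3-chloroperoxybenzoic acid, OOC(=O)c1cccc(Cl)c1
Why: Baeyer–Villiger oxidation of an electron-rich benzaldehyde with aryl migration (Dakin-type) gives the formate 4, which is methanolysed in the same flask.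

Step 4
Reactants: 5 3-(benzyloxy)-2,4-dimethoxyphenol; 6 3,4,5-trimethoxybenzaldehyde
Product: 8 rac-3-(benzyloxy)-6-[hydroxy(3,4,5-trimethoxyphenyl)methyl]-2,4-dimethoxyphenol, via bromomagnesium phenoxide 7 (not isolated)
Conditions: EtMgBr, Et2O, 0 °C; solvent exchanged to toluene; 6, rt; aq. NH4Cl
Reagents that add atoms: none
Why: Ortho-specific hydroxyalkylation of a bromomagnesium phenoxide in a non-coordinating solvent: magnesium binds phenoxide and aldehyde and delivers the aldehyde to the only free ortho carbon (the para carbon carries methoxy). The new carbinol centre is racemic and is erased in step 8.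

Step 5
Reactants: 9 (2R,5R)-hexane-2,5-diol
Product: 10 (2R,5R)-hexane-2,5-diyl dimethanesulfonate
Conditions: MsCl, Et3N, CH2Cl2, 0 °C
Reagents that add atoms: methanesulfonyl chloride, CS(Cl)(=O)=O
Why: Sulfonylation of both secondary alcohols, with retention at carbon.

Step 6
Reactants: 10 (2R,5R)-hexane-2,5-diyl dimethanesulfonate
Product: 11 (2S,5S)-2,5-dimethylthiolane (trans)
Conditions: Na2S·9H2O, DMSO, rt
Reagents that add atoms: sodium sulfide, [Na+].[Na+].[S-2]
Why: Double SN2 displacement by sulfide, the second one a 5-exo-tet closure; each carbon is inverted, so the (2R,5R) diol gives the (2S,5S) thiolane.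

Step 7
Reactants: 11 (2S,5S)-2,5-dimethylthiolane
Product: 12 (2S,5S)-1-ethyl-2,5-dimethylthiolan-1-ium tetrafluoroborate
Conditions: Et3OBF4, CH2Cl2, 0 °C to rt
Reagents that add atoms: triethyloxonium tetrafluoroborate, CC[O+](CC)CC.F[B-](F)(F)F
Why: S-Ethylation by a trialkyloxonium salt; the two lone pairs of the C2-symmetric sulfide are equivalent, so a single sulfonium salt forms.

Step 8
Reactants: 8 rac-3-(benzyloxy)-6-[hydroxy(3,4,5-trimethoxyphenyl)methyl]-2,4-dimethoxyphenol; 12 (2S,5S)-1-ethyl-2,5-dimethylthiolan-1-ium tetrafluoroborate
Product: 17 (2R,3S)-6-(benzyloxy)-5,7-dimethoxy-2-methyl-3-(3,4,5-trimethoxyphenyl)-2,3-dihydro-1-benzofuran, via sulfonium ylide 13 (not isolated), via benzylic carbonate 14 (not isolated), via ortho-quinone methide 15 (not isolated), via betaine 16 (not isolated)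
Conditions: 8, KN(SiMe3)2 (2.05 equiv), THF, −78 °C, then Boc2O (1.0 equiv), −78 to −40 °C; cannulated into 12 (1.5 equiv)/KN(SiMe3)2 (1.45 equiv), THF, −78 °C; then to 0 °C
Reagents that add atoms: none
Why: Proposed new method: the closest known reaction type is the base-mediated (4+1) annulation of ortho-quinone methides with carbonyl-stabilised sulfonium ylides or with sulfoxonium methylide (a Michael-initiated, Corey–Chaykovsky-type closure), extended here to a non-stabilised ethylide carried by a chiral sulfide. In the first flask the benzylic alkoxide of the dianion of 8 is acylated by Boc2O, and 14 loses tert-butyl carbonate by 1,4-elimination to give 15, because hydroxide itself cannot leave under base; in the second flask KN(SiMe3)2 removes a proton from the S-ethyl CH2 of 12 (the ring α-positions are hindered methines) to give 13. The ylide carbon adds to the exocyclic C3 of 15, which restores the aromatic ring and forms C2–C3, and the phenoxide of 16 then displaces the sulfide at C2 in a 5-exo-tet SN2 closure of ring A that forms O1–C2 with inversion. C2 is under reagent control: in 13 the ylide methyl points away from the thiolane ring, one face of the ylide carbon is flanked by a ring methyl and the other by a ring hydrogen, attack past the hydrogen gives the S-configured sulfonium carbon of 16, and the inversion turns it into 2R. C3 is set by the relative topicity of the same bond formation, for which the staggered approach with the bulky thiolanium anti to C3a and the ylide hydrogen over the aryl group leads to the betaine that closes to the trans ring. Because this addition is irreversible, trans/cis control is kinetic and is the least secure element. The step also needs the ortho- and not the para-quinone methide, which the benzyl group on the C6 oxygen secures, and conjugate rather than carbonyl attack, which rearomatisation secures.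

Step 9
Reactants: 17 (2R,3S)-6-(benzyloxy)-5,7-dimethoxy-2-methyl-3-(3,4,5-trimethoxyphenyl)-2,3-dihydro-1-benzofuran
Product: 18 (2R,3S)-5,7-dimethoxy-2-methyl-3-(3,4,5-trimethoxyphenyl)-2,3-dihydro-1-benzofuran-6-ol
Conditions: H2 (1 atm), Pd/C, EtOAc, rt
Reagents that add atoms: none
Why: Hydrogenolysis of the benzyl ether; the aryl methyl ethers, the ring ether (O1–C2 is not benzylic) and both stereocentres are untouched.

Step 10
Reactants: 18 (2R,3S)-5,7-dimethoxy-2-methyl-3-(3,4,5-trimethoxyphenyl)-2,3-dihydro-1-benzofuran-6-ol; 19 allyltrimethylsilane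
Product: 21 (2R,3S,3aS)-3a-allyl-5,7-dimethoxy-2-methyl-3-(3,4,5-trimethoxyphenyl)-3,3a-dihydro-1-benzofuran-6(2H)-one, via phenoxonium ion 20 (not isolated)
Conditions: PhI(OAc)2, 19 (5 equiv), (CF3)2CHOH, −20 °C; NaHCO3, cold work-up
Reagents that add atoms: none
Why: Two-electron oxidation of the phenol by the trivalent iodine reagent in the ionising, non-nucleophilic fluoroalcohol gives 20, which the allylsilane captures at the para carbon C3a (oxidative ipso-allylation of a para-alkyl phenol, a Hosomi–Sakurai-type step); the two ortho carbons are oxocarbenium-like and flanked, so the carbon nucleophile is expected at the all-carbon terminus. The C3 aryl group shields its own face of the adjacent C3a, so the allyl group should enter trans to it (3aS).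

Step 11
Reactants: 21 (2R,3S,3aS)-3a-allyl-5,7-dimethoxy-2-methyl-3-(3,4,5-trimethoxyphenyl)-3,3a-dihydro-1-benzofuran-6(2H)-one
Product: 23 (2R,3S,3aR,5S)-3a-allyl-5,7-dimethoxy-2-methyl-3-(3,4,5-trimethoxyphenyl)-3,3a,4,5-tetrahydro-1-benzofuran-6(2H)-one, via lithium enolate 22 (not isolated)
Conditions: LiBH(s-Bu)3, THF, −78 °C; then t-BuCO2H, THF, −78 °C; neutral, non-oxidative work-up
Reagents that add atoms: none
Why: Conjugate reduction by the hindered borohydride at C4, the only β-carbon with hydrogen (C7a is a fully substituted, deactivated vinylogous ester carbon), gives 22. Kinetic protonation at C5 should occur on the face opposite the pseudo-axial C3a allyl group, which is 1,3-related to C5, and this places the methoxy group cis to the allyl group (5S); the bulky acid and neutral work-up are meant to prevent later enolisation.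

## Compound list

1 | 2,6-dimethoxyphenol | COc1cccc(OC)c1O | starting material
2 | 2-(benzyloxy)-1,3-dimethoxybenzene | COc1cccc(OC)c1OCc1ccccc1 | intermediate
3 | 3-(benzyloxy)-2,4-dimethoxybenzaldehyde | COc1ccc(C=O)c(OC)c1OCc1ccccc1 | intermediate
4 | 3-(benzyloxy)-2,4-dimethoxyphenyl formate | COc1ccc(OC=O)c(OC)c1OCc1ccccc1 | intermediate
5 | 3-(benzyloxy)-2,4-dimethoxyphenol | COc1ccc(O)c(OC)c1OCc1ccccc1 | intermediate
6 | 3,4,5-trimethoxybenzaldehyde | COc1cc(C=O)cc(OC)c1OC | starting material
7 | bromomagnesium 3-(benzyloxy)-2,4-dimethoxyphenoxide | COc1ccc(O[Mg]Br)c(OC)c1OCc1ccccc1 | intermediate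
8 | rac-3-(benzyloxy)-6-[hydroxy(3,4,5-trimethoxyphenyl)methyl]-2,4-dimethoxyphenol | Oc1c(OC)c(OCc2ccccc2)c(OC)cc1C(O)c1cc(OC)c(OC)c(OC)c1 | intermediate
9 | (2R,5R)-hexane-2,5-diol | C[C@@H](O)CC[C@@H](C)O | starting material
10 | (2R,5R)-hexane-2,5-diyl dimethanesulfonate | C[C@@H](OS(C)(=O)=O)CC[C@@H](C)OS(C)(=O)=O | intermediate
11 | (2S,5S)-2,5-dimethylthiolane | C[C@H]1CC[C@H](C)S1 | intermediate
12 | (2S,5S)-1-ethyl-2,5-dimethylthiolan-1-ium tetrafluoroborate | CC[S+]1[C@@H](C)CC[C@@H]1C.F[B-](F)(F)F | intermediate
13 | (2S,5S)-2,5-dimethylthiolan-1-ium 1-ethylide | C[CH-][S+]1[C@@H](C)CC[C@@H]1C | intermediate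
14 | potassium rac-3-(benzyloxy)-6-[(tert-butoxycarbonyloxy)(3,4,5-trimethoxyphenyl)methyl]-2,4-dimethoxyphenoxide | [K+].[O-]c1c(OC)c(OCc2ccccc2)c(OC)cc1C(OC(=O)OC(C)(C)C)c1cc(OC)c(OC)c(OC)c1 | intermediate
15 | (6E)-3-(benzyloxy)-2,4-dimethoxy-6-(3,4,5-trimethoxybenzylidene)cyclohexa-2,4-dien-1-one | O=C1C(OC)=C(OCc2ccccc2)C(OC)=C/C1=C\c1cc(OC)c(OC)c(OC)c1 | intermediate
16 | 3-(benzyloxy)-6-[(1S,2S)-2-[(2S,5S)-2,5-dimethylthiolan-1-ium-1-yl]-1-(3,4,5-trimethoxyphenyl)propyl]-2,4-dimethoxyphenolate | [O-]c1c(OC)c(OCc2ccccc2)c(OC)cc1[C@H](c1cc(OC)c(OC)c(OC)c1)[C@H](C)[S+]1[C@@H](C)CC[C@@H]1C | intermediate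
17 | (2R,3S)-6-(benzyloxy)-5,7-dimethoxy-2-methyl-3-(3,4,5-trimethoxyphenyl)-2,3-dihydro-1-benzofuran | COc1c(OCc2ccccc2)c(OC)cc2c1O[C@H](C)[C@H]2c1cc(OC)c(OC)c(OC)c1 | intermediate
18 | (2R,3S)-5,7-dimethoxy-2-methyl-3-(3,4,5-trimethoxyphenyl)-2,3-dihydro-1-benzofuran-6-ol | COc1c(O)c(OC)cc2c1O[C@H](C)[C@H]2c1cc(OC)c(OC)c(OC)c1 | intermediate
19 | allyltrimethylsilane | C=CC[Si](C)(C)C | starting material
20 | phenoxonium ion of 18, drawn as its C5 oxocarbenium form | COC1=C2O[C@H](C)[C@@H](c3cc(OC)c(OC)c(OC)c3)C2=CC(=[O+]C)C1=O | intermediate
21 | (2R,3S,3aS)-3a-allyl-5,7-dimethoxy-2-methyl-3-(3,4,5-trimethoxyphenyl)-3,3a-dihydro-1-benzofuran-6(2H)-one | C=CC[C@]12C=C(OC)C(=O)C(OC)=C1O[C@H](C)[C@H]2c1cc(OC)c(OC)c(OC)c1 | intermediate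
22 | lithium (2R,3S,3aR)-3a-allyl-5,7-dimethoxy-2-methyl-3-(3,4,5-trimethoxyphenyl)-2,3,3a,4-tetrahydro-1-benzofuran-6-olate | C=CC[C@]12CC(OC)=C(O[Li])C(OC)=C1O[C@H](C)[C@H]2c1cc(OC)c(OC)c(OC)c1 | intermediate
23 | (2R,3S,3aR,5S)-3a-allyl-5,7-dimethoxy-2-methyl-3-(3,4,5-trimethoxyphenyl)-3,3a,4,5-tetrahydro-1-benzofuran-6(2H)-one | C=CC[C@]12C[C@H](OC)C(=O)C(OC)=C1O[C@H](C)[C@H]2c1cc(OC)c(OC)c(OC)c1 | target

## Step count and uncertain steps

Total step count: 11. Longest linear sequence: 8 steps (1, 2, 3, 4, 8, 9, 10, 11); steps 5 to 7 form the side branch to 12.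

**Step 8 (key step, proposed new method).**
- What may go wrong: C–C bond formation without facial preference at C3, giving cis/trans mixtures, because a non-stabilised ylide adds irreversibly. Loss of the ylide by α′,β-elimination or by proton transfer before it meets 15. Base-induced elimination of the sulfide from 16, whose C3–H is doubly benzylic. Decay of 15 before the transfer.
- Fallback: it keeps the (4+1) annulation but uses carbonyl-stabilised ylides, for which this annulation is established. It sets out from 8 and returns at 17. p-Toluenesulfinic acid in CH2Cl2 should convert 8 into the sulfone rac-3-(benzyloxy)-2,4-dimethoxy-6-[(4-methylphenyl)sulfonyl(3,4,5-trimethoxyphenyl)methyl]phenol F1, from which Cs2CO3 releases 15 at room temperature. A cinchona-alkaloid-derived ammonium salt of tert-butyl bromoacetate (the pseudo-enantiomeric series chosen for the required sense) supplies a chiral ester-stabilised ylide; because betaine formation is then reversible, the annulation should give the trans ester tert-butyl (2S,3S)-6-(benzyloxy)-5,7-dimethoxy-3-(3,4,5-trimethoxyphenyl)-2,3-dihydro-1-benzofuran-2-carboxylate F2. LiAlH4 reduces it to the alcohol [(2S,3S)-6-(benzyloxy)-5,7-dimethoxy-3-(3,4,5-trimethoxyphenyl)-2,3-dihydro-1-benzofuran-2-yl]methanol F3, TsCl/pyridine gives its 4-methylbenzenesulfonate F4, and LiBHEt3 displaces the sulfonate by hydride to give 17.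

**Step 10.**
- What may go wrong: allyl transfer to the methoxy-bearing ortho carbon C5 instead of C3a. Loss of the C3 proton from the oxidised intermediate, which gives a para-quinone methide and destroys the C3 centre. Attack on the aryl face. [3,3] drift of the allyl group in 21 on warming.
- Fallback: it replaces capture of a cation by conjugate addition to an enone in which C3a is the only electrophilic β-carbon. It sets out from 18 and returns at 21. NaIO4 in aqueous MeCN should remove the less hindered C5 methyl group oxidatively and give the ortho-quinone (2R,3S)-7-methoxy-2-methyl-3-(3,4,5-trimethoxyphenyl)-2,3-dihydro-1-benzofuran-5,6-dione F5. Hosomi–Sakurai conjugate allylation with 19 and TiCl4 in CH2Cl2 at −78 °C, anti to the aryl group, should give the enolised diketone (2R,3S,3aS)-3a-allyl-5-hydroxy-7-methoxy-2-methyl-3-(3,4,5-trimethoxyphenyl)-3,3a-dihydro-1-benzofuran-6(2H)-one F6. O-Methylation with Me2SO4 and K2CO3 in acetone then gives 21.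

**Step 11.**
- What may go wrong: carbonyl (1,2) reduction. Slow hydride delivery to C4, which is neopentyl and flanked on both faces. Protonation on the allyl face, or enolisation after protonation with loss of the C5 configuration.
- Fallback: it separates hydride delivery from protonation through an isolable enol ether. It sets out from 21 and returns at 23. Copper hydride catalysis with [(Ph3P)CuH]6 and Et3SiH in toluene, which is specific for 1,4-reduction and leaves the terminal alkene alone, should give triethylsilyl (2R,3S,3aR)-3a-allyl-5,7-dimethoxy-2-methyl-3-(3,4,5-trimethoxyphenyl)-2,3,3a,4-tetrahydro-1-benzofuran-6-yl ether F7. Protodesilylation at −78 °C with a buffered fluoride and acid source then sets C5 in a separate, tunable step. If the wrong epimer still prevails, the mixture can be equilibrated with mild base and the 5S isomer separated and recycled.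

**Step 4.**
- What may go wrong: ionisation of the magnesium salt of the product to the quinone methide and its capture by a second phenoxide (triarylmethane formation). Acid-promoted self-condensation of 8 during purification.
- Fallback: it forms the same C–C bond from the other side. It sets out from 5 and returns at 8. Ortho-formylation with MgCl2, Et3N and paraformaldehyde in MeCN gives 4-(benzyloxy)-2-hydroxy-3,5-dimethoxybenzaldehyde F8, and commercial 3,4,5-trimethoxyphenylmagnesium bromide (2.2 equiv, THF, 0 °C) adds to it to give 8.

## Further compounds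

F1 | step 8 | rac-3-(benzyloxy)-2,4-dimethoxy-6-[(4-methylphenyl)sulfonyl(3,4,5-trimethoxyphenyl)methyl]phenol | Oc1c(OC)c(OCc2ccccc2)c(OC)cc1C(c1cc(OC)c(OC)c(OC)c1)S(=O)(=O)c1ccc(C)cc1
F2 | step 8 | tert-butyl (2S,3S)-6-(benzyloxy)-5,7-dimethoxy-3-(3,4,5-trimethoxyphenyl)-2,3-dihydro-1-benzofuran-2-carboxylate | COc1c(OCc2ccccc2)c(OC)cc2c1O[C@H](C(=O)OC(C)(C)C)[C@H]2c1cc(OC)c(OC)c(OC)c1
F3 | step 8 | [(2S,3S)-6-(benzyloxy)-5,7-dimethoxy-3-(3,4,5-trimethoxyphenyl)-2,3-dihydro-1-benzofuran-2-yl]methanol | COc1c(OCc2ccccc2)c(OC)cc2c1O[C@H](CO)[C@H]2c1cc(OC)c(OC)c(OC)c1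
F4 | step 8 | [(2S,3S)-6-(benzyloxy)-5,7-dimethoxy-3-(3,4,5-trimethoxyphenyl)-2,3-dihydro-1-benzofuran-2-yl]methyl 4-methylbenzenesulfonate | COc1c(OCc2ccccc2)c(OC)cc2c1O[C@H](COS(=O)(=O)c1ccc(C)cc1)[C@H]2c1cc(OC)c(OC)c(OC)c1
F5 | step 10 | (2R,3S)-7-methoxy-2-methyl-3-(3,4,5-trimethoxyphenyl)-2,3-dihydro-1-benzofuran-5,6-dione | COC1=C2O[C@H](C)[C@@H](c3cc(OC)c(OC)c(OC)c3)C2=CC(=O)C1=O
F6 | step 10 | (2R,3S,3aS)-3a-allyl-5-hydroxy-7-methoxy-2-methyl-3-(3,4,5-trimethoxyphenyl)-3,3a-dihydro-1-benzofuran-6(2H)-one | C=CC[C@]12C=C(O)C(=O)C(OC)=C1O[C@H](C)[C@H]2c1cc(OC)c(OC)c(OC)c1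
F7 | step 11 | triethylsilyl (2R,3S,3aR)-3a-allyl-5,7-dimethoxy-2-methyl-3-(3,4,5-trimethoxyphenyl)-2,3,3a,4-tetrahydro-1-benzofuran-6-yl ether | C=CC[C@]12CC(OC)=C(O[Si](CC)(CC)CC)C(OC)=C1O[C@H](C)[C@H]2c1cc(OC)c(OC)c(OC)c1
F8 | step 4 | 4-(benzyloxy)-2-hydroxy-3,5-dimethoxybenzaldehyde | COc1cc(C=O)c(O)c(OC)c1OCc1ccccc1
A1 | alternative 1 | 3a-allyl-5,7-dimethoxy-2-methyl-4,5-dihydro-1-benzofuran-3,6(2H,3aH)-dione, configured at C2, C3a and C5 as in 23 | C=CC[C@]12C[C@H](OC)C(=O)C(OC)=C1O[C@H](C)C2=O
A2 | alternative 1 | (5R)-3-allyl-4-hydroxy-5-methylfuran-2(5H)-one | C[C@H]1OC(=O)C(CC=C)=C1O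
A3 | alternative 1 | 1,3-dimethoxybut-3-en-2-one | COCC(=O)C(=C)OC
A4 | alternative 2 | cis-fused tert-butyldimethylsilyl enol ether with C7a–H, C5 epimeric to 23 | C=CC[C@]12C[C@@H](OC)C(O[Si](C)(C)C(C)(C)C)=C(OC)[C@H]1O[C@H](C)[C@H]2c1cc(OC)c(OC)c(OC)c1
A5 | alternative 2 | open-chain triene: 2-allyl-allyl carbinol ether of a 1,2,4-trioxygenated 3-silyloxy diene, C2/C3 configured as in 23 | C=CCC(=C)[C@H](c1cc(OC)c(OC)c(OC)c1)[C@@H](C)O/C=C(OC)/C(O[Si](C)(C)C(C)(C)C)=C/OC
A6 | alternative 3 | cis-fused trimethylsilyl dienol ether with C7a–H | C=CC[C@]12C=C(OC)C(O[Si](C)(C)C)=C(OC)[C@H]1O[C@H](C)[C@H]2c1cc(OC)c(OC)c(OC)c1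
A7 | alternative 3 | 4-allyl-4-[2-hydroxy-1-(3,4,5-trimethoxyphenyl)propyl]-2,6-dimethoxycyclohexa-2,5-dien-1-one, side chain configured as C2/C3 of 23 | C=CCC1(C=C(OC)C(=O)C(OC)=C1)[C@H](c1cc(OC)c(OC)c(OC)c1)[C@@H](C)O
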